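The vessel is closed, stirred and held at one temperature, and in it incoming ligand replaces leaving ligand on the starting complex, first at one place, then at a second.

| flask | starting complex | incoming ligand | leaving ligand | remark | time |
|---|---|---|---|---|---|
| noon | 0.040 M | 0.040 M | 0.10 M | run made earlier |  |
| spring | 0.090 M | 0.040 M | 0.10 M | run made earlier |  |
| winter | 0.22 M | 0.040 M | 0.10 M | run made earlier |  |
| Friday's | 0.050 M | 0.0400 M | 0.100 M |  | 15 min |
| Thursday's | 0.20 M | 0.0400 M | 0.100 M |  | 25 min |

- noon (time / min: complex with two exchanged / %): 2.00: 1.9; 4.00: 4.6; 6.00: 8.4; 8.00: 10.6; 10.0: 14.9
- spring (time / min: complex with two exchanged / %): 1.00: 0; 2.50: 1.6; 5.00: 3.2; 8.00: 4.9; 10.0: 5.6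
- winter (time / min: complex with two exchanged / %): 2.00: 0.5; 4.00: 1.8; 6.00: 1.2; 8.00: 1.0; 10.0: 1.4

(scatter of a reading: 0.5 percentage points)

- a reading or a percentage of complex with two exchanged counts all its forms, free or not

1. which one finishes higher in amount of complex with two exchanged, in percent of the starting complex charged ("neither" within 2 percentage points) (Friday's / Thursday's / neither)
2. amount of complex with two exchanged at the end, in percent of the starting complex charged, Friday's
3. amount of complex with two exchanged at the end, in percent of the starting complex charged, Thursday's

1. Write the balance of incoming ligand, the limiting reagent: its 0.0400 M is less than the 0.050 M of starting complex in Friday's and the 0.20 M in Thursday's. Each complex with one exchanged has taken one ligand, and each complex with two exchanged, in whatever form, has taken two.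

2. Now take a bench rule of thumb. Suppose the ligand lands at random on the places. Then the filled fraction of places is the ligand charged over twice the complex charged, and the square of that fraction is the part of the complexes with both places filled. Friday's gives 16.0%; this square, the random share, is what you carry along. Thursday's gives 1.00%.

3. Test it on the earlier runs. The winter run has a share of 0.826%, and its last reading is 1.4%, about one scatter above. The spring run has a share of 4.94%, and it reads 4.9% at 8.00 min and 5.6% at 10.0 min.

4. The rule assumes the ligand has finished reacting, and that takes time. The noon run made product at a mean pace of 5.96 × 10⁻⁴ M min⁻¹. Borrow this pace for the other flasks, divide the time it needs to reach the share by the length of the run, and you have the border ratio. Above 1, the run is too short at this pace. It is 0.895 for Friday's and 0.134 for Thursday's. The noon run stands at 1.68 and was still rising at its last reading. So I expect Thursday's near its share and Friday's just below its own.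

5. The forecast names Friday's, with 16% against 1.6%, the latter above my Thursday's share, and holds that “the limit looks like equilibrium rather than kinetics”.

6. The flasks give 15.0% for Friday's and 1.38% for Thursday's.

    complex with one exchanged + incoming ligand → leaving ligand + complex with two exchanged (k = 2.40 M⁻¹ min⁻¹)
    starting complex + complex with two exchanged ⇌ idle adduct, settled at all times (K = 58.0 M⁻¹)
    starting complex + incoming ligand → leaving ligand + complex with one exchanged (k = 3.30 M⁻¹ min⁻¹)

In Friday's, the exchange on starting complex used incoming ligand 4.1 times as fast as the exchange on complex with one exchanged at 3.00 min, but 1.4 times as fast at 15.0 min, with 14% of its charge left. Friday's 15.0% is a point on the way: left until 150 min, that flask stands at 20.2%, more than the share of 16.0%. In the same flask as Friday's but with 0.020 M of starting complex, the share is 100% and the border ratio 2.24, beyond the border. That flask gives 31.1%, with 49% of its ligand left.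

(Readings and results are simulated on assumed constants, and the scatter is random.)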